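**Plan**
- Cuts (retro): first the four O–MOM bonds. Then C2–C1' between pyranone ring C and ring B, giving C2–H chromone 10 and aryl bromide 12. Then O1–C2/C2–C3 (C2 leaves as a one-carbon unit, giving ketone 8), then C3–CH2 of the prenyl chain, and last C8–CMe2 by retro-Claisen to the 4-O-prenyl ether 3 of phloroacetophenone.
- Forward: ring A is bought. O-prenylation and aromatic Claisen rearrangement place the 1,1-dimethylallyl group while ring A still has a mirror plane (C3 = C5), so no C6/C8 question arises there.
- Two MOM groups take the two accessible hydroxyls and leave the hindered, chelated OH beside the tert-alkyl group. This oxygen becomes O1 and fixes the side chain at C8. Enolate prenylation sets the C3 chain and aminomethylenation closes ring C.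
- Ring B is joined last, to the fully decorated A/C half, at the most hindered sp2–sp2 bond (flanked by C3-prenyl and the 2'-oxygen). Global MOM removal ends the route.
- Enabling feature: the C2–H of ring C is bound to O1 and stands β to the C4 carbonyl (a vinylogous formate C–H). It is the only acidic ring C–H once C3 carries prenyl, so the chromone needs no halogen or other handle.
- Stereochemistry: none to set, because the target has no stereocentre, no E/Z alkene and no stable axis.

Key step: step 7

Assumption: the SMILES carries no stereo descriptor and the structure is achiral, so "single enantiomer" is read as the one constitution shown. The only sp3 stereocentre met on the way (dienone 4) is transient and is lost on tautomerisation.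

Step 1
Reactants: 1 2,4,6-trihydroxyacetophenone (phloroacetophenone); 2 prenyl bromide (1-bromo-3-methylbut-2-ene)
Product: 3 1-[2,6-dihydroxy-4-(3-methylbut-2-enyloxy)phenyl]ethan-1-one
Conditions: K2CO3 (1.0 equiv), 2 (1.0 equiv), acetone, reflux
Reagents that add atoms: none
Why: Williamson etherification, in which the 4-OH is the most acidic hydroxyl and the only one not held in a hydrogen bond to the acetyl C=O, so one equivalent of weak base and bromide in an aprotic solvent should alkylate this oxygen rather than the chelated 2-/6-OH or a ring carbon.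

Step 2
Reactants: 3 1-[2,6-dihydroxy-4-(3-methylbut-2-enyloxy)phenyl]ethan-1-one
Product: 5 1-[2,4,6-trihydroxy-3-(2-methylbut-3-en-2-yl)phenyl]ethan-1-one, via ortho-dienone 4 (not isolated)
Conditions: PhNEt2, 200 °C, sealed tube, Ar, short reaction time
Reagents that add atoms: none
Why: Aromatic Claisen rearrangement ([3,3]-sigmatropic shift with allyl inversion) should deliver the tertiary carbon of the prenyl unit to C3, which equals C5 by symmetry, after which dienone 4 tautomerises to the arene, while the acetyl-blocked para position prevents a productive Cope relay to a linear prenyl group and the basic solvent suppresses acid-induced ring closure.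

Step 3
Reactants: 5 1-[2,4,6-trihydroxy-3-(2-methylbut-3-en-2-yl)phenyl]ethan-1-one
Product: 6 1-[2-hydroxy-4,6-bis(methoxymethoxy)-3-(2-methylbut-3-en-2-yl)phenyl]ethan-1-one
Conditions: MOMCl (2.2 equiv), i-Pr2NEt (2.5 equiv), CH2Cl2, 0 °C to rt
Reagents that add atoms: chloromethyl methyl ether (MOMCl), COCCl
Why: Site-selective MOM acetalisation, in which the non-chelated 4-OH and the 6-OH (flanked only by H-5 and acetyl) should react while the 2-OH, wedged between the tert-alkyl and acetyl groups and locked in the hydrogen bond to C=O, stays free, which is the pattern known from partial alkylation of 3-alkylphloroacetophenones and the choice that puts the side chain at C8.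

Step 4
Reactants: 6 1-[2-hydroxy-4,6-bis(methoxymethoxy)-3-(2-methylbut-3-en-2-yl)phenyl]ethan-1-one; 2 prenyl bromide
Product: 8 1-[2-hydroxy-4,6-bis(methoxymethoxy)-3-(2-methylbut-3-en-2-yl)phenyl]-5-methylhex-4-en-1-one, via dilithium dianion 7 (not isolated)
Conditions: LDA (2.2 equiv), THF, −78 to −20 °C; 2 (1.0 equiv), −78 to 0 °C; AcOH quench
Reagents that add atoms: none
Why: Alkylation of the dianion of an o-hydroxyaryl methyl ketone, in which the terminal enolate carbon is far more nucleophilic than the hindered, lithium-chelated phenoxide, prenyl bromide reacts by SN2 at its primary carbon, and the absence of excess bromide limits double alkylation.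

Step 5
Reactants: 8 1-[2-hydroxy-4,6-bis(methoxymethoxy)-3-(2-methylbut-3-en-2-yl)phenyl]-5-methylhex-4-en-1-one
Product: 10 5,7-bis(methoxymethoxy)-8-(2-methylbut-3-en-2-yl)-3-(3-methylbut-2-enyl)-4H-chromen-4-one, via enaminone 9 (not isolated)
Conditions: t-BuOCH(NMe2)2 (3 equiv), PhMe, 110 °C, N2 sweep
Reagents that add atoms: tert-butoxybis(dimethylamino)methane (Bredereck's reagent), CN(C)C(OC(C)(C)C)N(C)C
Why: Enaminone route to chromones, in which the reagent aminomethylenates the α-CH2 to give 9 and the neighbouring phenol attacks its β-carbon (6-endo-trig addition–elimination with loss of Me2NH) as in the known conversion of o-hydroxyaryl alkyl or benzyl ketones into 3-substituted chromones and isoflavones, the tert-butoxy aminal being preferred to DMF dimethyl acetal because it is more reactive toward a non-benzylic CH2 and cannot O-methylate the phenol.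

Step 6
Reactants: 11 4-bromoresorcinol (4-bromobenzene-1,3-diol)
Product: 12 1-bromo-2,4-bis(methoxymethoxy)benzene
Conditions: MOMCl (2.4 equiv), i-Pr2NEt (3 equiv), CH2Cl2, 0 °C to rt
Reagents that add atoms: chloromethyl methyl ether (MOMCl), COCCl
Why: Standard MOM protection of both phenols, giving acetals that tolerate the organozinc step and leave in the same operation as those of ring A.

Step 7
Reactants: 10 5,7-bis(methoxymethoxy)-8-(2-methylbut-3-en-2-yl)-3-(3-methylbut-2-enyl)-4H-chromen-4-one; 12 1-bromo-2,4-bis(methoxymethoxy)benzene
Product: 14 2-[2,4-bis(methoxymethoxy)phenyl]-5,7-bis(methoxymethoxy)-8-(2-methylbut-3-en-2-yl)-3-(3-methylbut-2-enyl)-4H-chromen-4-one, via chromon-2-ylzinc chloride 13 (not isolated)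
Conditions: TMPZnCl·LiCl (1.3 equiv), THF, 25 to 45 °C; then 12 (1.2 equiv), Pd(OAc)2 (3 mol %), SPhos (6 mol %), THF, 55 °C
Reagents that add atoms: none
Why: The zinc amide removes the C2–H of pyranone ring C, the one ring C–H bound to O1 and β to the C4 carbonyl, to give alkenylzinc 13, after which Pd(0)/SPhos inserts into the C–Br bond of 12, 13 transmetalates and reductive elimination forms the C2–C1' bond (one-pot C–H zincation/Negishi cross-coupling). The closest known reaction type is the TMP-zinc-amide metalation of chromones followed by Negishi arylation, an established entry to flavones. No ring is closed and no stereocentre is formed, and the new axis carries only two ortho substituents (C3-prenyl and 2'-OMOM), so it should rotate freely. Site selectivity is needed against C3, against C6–H between the two OMOM groups and against the doubly allylic C3–CH2: C3 is blocked by the prenyl chain, and the mild zinc amide, unlike lithium bases, should neither metalate an alkoxy-flanked arene C–H or an unactivated allylic C–H nor add to C4=O. Chemoselectivity at palladium is needed against Heck insertion into the side-chain alkenes, and it is secured by fast transmetalation from zinc, the absence of a Heck base and the hindrance of both alkenes (neopentyl-type vinyl, trisubstituted prenyl). The bulky, electron-rich biarylphosphine is chosen because the bond is flanked on both sides and the bromide is electron-rich, and the step completes the whole carbon skeleton from two fully decorated halves.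

Step 8
Reactants: 14 2-[2,4-bis(methoxymethoxy)phenyl]-5,7-bis(methoxymethoxy)-8-(2-methylbut-3-en-2-yl)-3-(3-methylbut-2-enyl)-4H-chromen-4-one
Product: 15 nigrasin I, 2-(2,4-dihydroxyphenyl)-5,7-dihydroxy-8-(2-methylbut-3-en-2-yl)-3-(3-methylbut-2-enyl)-4H-chromen-4-one
Conditions: conc HCl (catalytic), MeOH–THF, 40 °C
Reagents that add atoms: none
Why: Acid-catalysed transacetalisation of the four aryl MOM ethers to methanol, a deprotection with close precedent on C-prenylated flavonoids, should be much faster at this acidity and temperature than protonation of the trisubstituted prenyl alkene or of the monosubstituted vinyl group.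

**Compound list**
1 | 2,4,6-trihydroxyacetophenone | CC(=O)c1c(O)cc(O)cc1O | starting material
2 | prenyl bromide (1-bromo-3-methylbut-2-ene) | CC(C)=CCBr | starting material
3 | 1-[2,6-dihydroxy-4-(3-methylbut-2-enyloxy)phenyl]ethan-1-one | CC(=O)c1c(O)cc(OCC=C(C)C)cc1O | intermediate
4 | 4-acetyl-3,5-dihydroxy-6-(2-methylbut-3-en-2-yl)cyclohexa-2,4-dien-1-one (racemic, transient, not isolated) | CC(=O)C1=C(O)C(C(C)(C)C=C)C(=O)C=C1O | intermediate
5 | 1-[2,4,6-trihydroxy-3-(2-methylbut-3-en-2-yl)phenyl]ethan-1-one | CC(=O)c1c(O)cc(O)c(C(C)(C)C=C)c1O | intermediate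
6 | 1-[2-hydroxy-4,6-bis(methoxymethoxy)-3-(2-methylbut-3-en-2-yl)phenyl]ethan-1-one | CC(=O)c1c(O)c(C(C)(C)C=C)c(OCOC)cc1OCOC | intermediate
7 | dilithium phenoxide–enolate of 6 (not isolated) | C=C([O-])c1c([O-])c(C(C)(C)C=C)c(OCOC)cc1OCOC.[Li+].[Li+] | intermediate
8 | 1-[2-hydroxy-4,6-bis(methoxymethoxy)-3-(2-methylbut-3-en-2-yl)phenyl]-5-methylhex-4-en-1-one | CC(C)=CCCC(=O)c1c(O)c(C(C)(C)C=C)c(OCOC)cc1OCOC | intermediate
9 | 2-[(dimethylamino)methylidene] derivative of 8 (enaminone, alkene geometry of no consequence, not isolated) | CN(C)C=C(CC=C(C)C)C(=O)c1c(O)c(C(C)(C)C=C)c(OCOC)cc1OCOC | intermediate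
10 | 5,7-bis(methoxymethoxy)-8-(2-methylbut-3-en-2-yl)-3-(3-methylbut-2-enyl)-4H-chromen-4-one | C=CC(C)(C)c1c(OCOC)cc(OCOC)c2c(=O)c(CC=C(C)C)coc12 | intermediate
11 | 4-bromoresorcinol | Oc1ccc(Br)c(O)c1 | starting material
12 | 1-bromo-2,4-bis(methoxymethoxy)benzene | COCOc1ccc(Br)c(OCOC)c1 | intermediate
13 | [5,7-bis(methoxymethoxy)-8-(2-methylbut-3-en-2-yl)-3-(3-methylbut-2-enyl)-4-oxo-4H-chromen-2-yl]zinc chloride (LiCl complex, not isolated) | C=CC(C)(C)c1c(OCOC)cc(OCOC)c2c(=O)c(CC=C(C)C)c([Zn]Cl)oc12 | intermediate
14 | 2-[2,4-bis(methoxymethoxy)phenyl]-5,7-bis(methoxymethoxy)-8-(2-methylbut-3-en-2-yl)-3-(3-methylbut-2-enyl)-4H-chromen-4-one | C=CC(C)(C)c1c(OCOC)cc(OCOC)c2c(=O)c(CC=C(C)C)c(-c3ccc(OCOC)cc3OCOC)oc12 | intermediate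
15 | nigrasin I | C=CC(C)(C)c1c(O)cc(O)c2c(=O)c(CC=C(C)C)c(-c3ccc(O)cc3O)oc12 | target

Total step count: 8. Longest linear sequence: 7 (steps 1, 2, 3, 4, 5, 7, 8). Step 6 is the one-step side branch.

**Steps most likely to fail**

Step 7. Zincation of the 3-alkylated ring may stay incomplete. Transmetalation or reductive elimination at the doubly flanked C2 may also be so slow that the organozinc is lost by protonation or homocoupling. The fallback reverses the polarity, with an electrophilic chromone and no metalation of ring C. It sets out from 8 and 12 and comes back at 14.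
- Ketone 8 is condensed with CS2 (KOt-Bu, THF) to the 4-hydroxy-3-prenylchromene-2-thione F1.
- S-methylation (MeI, K2CO3, acetone) gives the 2-(methylthio)chromone F2, a vinylogous thiol ester.
- Bromide 12 is converted by Br/Li exchange (n-BuLi, −78 °C), B(Oi-Pr)3 and hydrolysis into 2,4-bis(methoxymethoxy)phenylboronic acid F3.
- F2 and F3 are joined by base-free Liebeskind–Srogl coupling (Pd2(dba)3, tri(2-furyl)phosphine, CuTC, THF, 50 °C) to give 14.

Step 2. At the temperature the [3,3] shift needs, the freed phenol and its neighbour flank the new side chain. They may react on by a hydrogen shift of the abnormal-Claisen type or by ring closure onto the vinyl group, and the ether may also lose its prenyl group. The fallback intercepts every phenol as it forms. It sets out from 3 and comes back at 5.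
- Ether 3 is silylated with N,O-bis(trimethylsilyl)acetamide to the bis(trimethylsilyl) ether F4.
- F4 is heated in the same silylating medium (BSA, PhNEt2, 190 °C), so the phenol released by rearrangement is captured at once as the tris(trimethylsilyl) ether F5.
- Mild methanolysis (catalytic K2CO3, MeOH, 0 °C) then gives 5.

Step 8. Cleavage of the hindered 7-OMOM group may be slow enough for acid-induced addition of solvent or of a neighbouring phenol to the side-chain alkenes to compete. The fallback avoids protic acid. It sets out from 14 and comes back at 15.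
- TMSOTf/2,2'-bipyridyl (MeCN, 0 °C to rt) exchanges the four aryl MOM ethers for silyl ethers to give the tetrakis(trimethylsilyl) ether F6.
- Water at rt then hydrolyses F6 to 15.

**Further compounds**
F1 | step 7 | 4-hydroxy-5,7-bis(methoxymethoxy)-8-(2-methylbut-3-en-2-yl)-3-(3-methylbut-2-enyl)-2H-chromene-2-thione | C=CC(C)(C)c1c(OCOC)cc(OCOC)c2c(O)c(CC=C(C)C)c(=S)oc12
F2 | step 7 | 5,7-bis(methoxymethoxy)-8-(2-methylbut-3-en-2-yl)-3-(3-methylbut-2-enyl)-2-(methylsulfanyl)-4H-chromen-4-one | C=CC(C)(C)c1c(OCOC)cc(OCOC)c2c(=O)c(CC=C(C)C)c(SC)oc12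
F3 | step 7 | 2,4-bis(methoxymethoxy)phenylboronic acid | COCOc1ccc(B(O)O)c(OCOC)c1
F4 | step 2 | 1-[4-(3-methylbut-2-enyloxy)-2,6-bis(trimethylsilyloxy)phenyl]ethan-1-one | CC(=O)c1c(O[Si](C)(C)C)cc(OCC=C(C)C)cc1O[Si](C)(C)C
F5 | step 2 | 1-[3-(2-methylbut-3-en-2-yl)-2,4,6-tris(trimethylsilyloxy)phenyl]ethan-1-one | CC(=O)c1c(O[Si](C)(C)C)cc(O[Si](C)(C)C)c(C(C)(C)C=C)c1O[Si](C)(C)C
F6 | step 8 | nigrasin I tetrakis(trimethylsilyl) ether | C=CC(C)(C)c1c(O[Si](C)(C)C)cc(O[Si](C)(C)C)c2c(=O)c(CC=C(C)C)c(-c3ccc(O[Si](C)(C)C)cc3O[Si](C)(C)C)oc12
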